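## Structural features

The target is a 2-arylbenzofuran with no stereocentres. Ring B (4-hydroxy-2-methoxyphenyl) is bonded to C2 of the furan ring, and C3 carries a formyl group. Ring A is a fully differentiated phloroglucinol: one oxygen is the furan O1 on C7a, one is a free hydroxyl on C4, one is a methyl ether on C6, with a prenyl group on C5 and hydrogen on C7. The fragile elements are the prenyl alkene next to a free phenol (acid closes it to a chroman), the electron-rich aldehyde beside the C4 hydroxyl, and two oxidisable phenols. The real difficulty is regiochemical: the three ring A oxygens must be told apart, prenyl must go to C5 and not C7, and the carbonyl carbon must go to C3 rather than to the activated ring A. The key step exploits the fact that C3a and C7a are neighbouring ring A carbons and that the C4 oxygen sits directly beside C3a. As a triflate on an aryne spanning C3a–C7a, that oxygen directs the incoming ylide oxygen to C7a and leaves the carbanion on C3a for bonding to C3. The same C4 oxygen later delivers the prenyl group to C5 by a sigmatropic shift, because C3a, its other ortho carbon, is blocked.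

## Logic of the disconnections

**25 to 24.** The bond cut is the O–CH2 bond of the acetal on the ring B oxygen. This phenol would compete with the C4 hydroxyl in every O-functionalisation and would not survive the oxidant that makes 13, so it stays masked to the end. The gain is that only one free phenol is present at any earlier stage. The forward step must spare a prenyl group beside a free phenol and an aldehyde, so it has to be dilute acid at room temperature.

**24 to 23 to 22.** No skeletal bond is cut; the C3 carbon is traced from aldehyde through primary alcohol to methyl ester. The ester is the form in which the key step delivers this carbon, and it is inert to fluoride, amine base and heat in between. The forward steps need a hydride that reduces a hindered ester beside a free phenol, and an oxidant that takes the heterobenzylic alcohol but not the phenol or the alkene.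

**22 to 21.** The C5–CH2 bond of the prenyl group is cut and reconnected through the tertiary carbon to the C4 oxygen (the [3,3] retron). Direct electrophilic prenylation could not distinguish C5 from C7, whereas a shift from O4 can only end on C5. The gain is that the regiochemistry is inherited from an oxygen substituent. The forward step needs heat without acid, and the ether must be the 1,1-dimethylallyl isomer because the allyl unit inverts.

**21 to 20 to 17 and 18 (through 19).** The O4–C(tertiary) bond is cut and the alkene is traced to an alkyne. Tertiary allylic aryl ethers are not accessible by direct substitution, whereas tertiary propargylic ones are under copper catalysis. The gain is a cheap five-carbon unit, 18. The forward steps must alkylate a hindered, hydrogen-bonded phenol and stop the hydrogenation at the alkene.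

**17 to 16.** The O4–S bond is cut. The sulfonyl group is both the polarising group and the protecting group of O4 during the annulation, so O4 and O6 are differentiated without any selective dealkylation. The forward step must cleave S–O without touching the ester.

**16 to 8 and 13 (through 14 and 15).** The bonds cut are O1–C7a and C3–C3a. This removes the furan ring in one operation and leaves a symmetrical aryne precursor and a single reagent that carries ring B, C2, C3 and the carboxyl carbon. Because 8 is symmetrical, only one aryne can form. The forward step must add oxygen first, at the carbon remote from the triflate, and must close the ring before the carbanion beside the triflate expels it.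

**13 to 12 to 10 and 11, and 10 to 9.** The cuts are the C–I bond of the ylide, the C–C bond between the acetyl carbon and the carbonate carbon (crossed Claisen retron), and the acetal O–CH2 bond. All three are standard, and the gain is two purchasable compounds. The only demand is that the acetal survives base and trivalent iodine.

**8 to 7 to 6 to 2 to 1 (3, 4, 5 in the flask).** The cuts are the two O–S bonds, the C–Si bond and the carbamate C–O bonds. The carbon between the two oxygens of 1 is flanked by two directing groups in 2, so it is the site of lithiation. N-Isopropyl carbamates are chosen over N,N-dialkyl ones because they cleave under mild amine base and can be triflated in the same flask, so the acid-sensitive C–Si bond of 7 is never exposed. The forward step must lithiate between the carbamates, not beside the methoxy group, and both N–H bonds must be silylated first.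

## Other disconnections considered

**Alternative 1:** The cut removes both substituents of the furan carbons at once, C2–ring B and C3–CHO.
- Forward step: 4,6-dimethoxybenzofuran A2 would be lithiated at C2 and combined with the ring B pinacol boronate A3 to give a boronate complex. A chloroiminium electrophile would attack C3 and trigger the 1,2-shift of ring B from boron to C2, and oxidative work-up with NaBO3 would restore the furan and free the aldehyde, giving A1.
- In favour: it is convergent, A2 and A3 are simple, and C3 arrives directly at the aldehyde oxidation level. On redox economy it is better than the chosen plan, which needs a reduction and an oxidation.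
- Against: an electrophile-triggered 1,2-shift of a benzofuranyl boronate with a chloroiminium carbon electrophile would be new chemistry. The doubly activated C5 and C7 of A2 could take the electrophile instead, and the migrating group is an ortho-substituted aryl. A1 also carries methyl ethers on both O4 and O6, so a chelation-controlled mono-demethylation must pick one of three methoxy groups while the silyl ether survives a Lewis acid.
- Comparison: the chosen plan differentiates O4 from O6 from the first step, a structural advantage. Mechanistically the chosen annulation is a known reaction type with one open regiochemical question, whereas the alternative has two unproven selectivities. On step count the alternative is equal or better if both selectivities hold.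

**Alternative 2:** The cut removes ring A by breaking C3a–C4, C4–C5 and C6–C7.
- Forward step: irradiation of the furyl diazo ketone A5 would give a furylketene by Wolff rearrangement. This would add to the methoxyalkyne A6 to give a cyclobutenone, which on heating would open and reclose onto the free furan β-carbon to give phenol A4.
- In favour: the C4 hydroxyl, C5 prenyl and C6 methoxy groups are placed by the polarity of the ynol ether in a single pericyclic cascade. No Claisen sequence and no triflate cleavage are needed, and only reduction, oxidation and desilylation follow A4. On steps after the key step and on predictability of regiochemistry it is better than the chosen plan.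
- Against: A5 is a trisubstituted furan that needs its own multistep synthesis and a diazo transfer, and A6 is a sensitive ynol ether. The step uses ultraviolet light and a diazo compound in the presence of an electron-rich aryl silyl ether and an alkene.
- Comparison: the alternative moves the difficulty into the furan precursor, so the total count should be equal or higher. The chosen plan uses purchasable aromatics and room-temperature ionic chemistry but must prove an aryne regiochemistry that the alternative does not face.

**Alternative 3:** The cut is the C2=C3 bond of the furan.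
- Forward step: the keto ester A8 would be treated with low-valent titanium from TiCl3 and zinc. The ketone carbon and the ester carbonyl carbon would couple to close the furan, giving A7.
- In favour: intramolecular carbonyl coupling of ortho-acyloxyaryl ketones to benzofurans is well established. The ring fusion is fixed by the substitution of the ketone, so there is no regiochemical question in the ring closure; on this point it is better than the chosen plan. The ester A8 is made by a trivial acylation.
- Against: C3 arrives as a methyl group. It must be oxidised to the aldehyde on an electron-rich benzofuran, where radical or selenium-based oxidants would also attack ring A. The three phloroglucinol oxygens of the ketone must be differentiated by selective protection beforehand, the benzyl group must leave before the prenyl group arrives, and the conditions are strongly reducing.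
- Comparison: both plans close one ring. The alternative is more certain in the ring closure, but the chosen plan is better in redox economy because C3 comes in at the carboxyl level. The alternative is probably longer.

Key step: step 7

Assumption: 1, 9, 11 and 18 are purchased. The connectivity of 8, 13, 14 and 16 was checked against the target numbering (aryne carbon remote from the triflate becomes C7a) and needs no correction. The orientation of addition to 14 is argued from the distortion of 3-oxygenated arynes and is not established for this aryne.

## Route

Step 1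
Reactants: 1 5-methoxyresorcinol
Product: 2 5-methoxy-1,3-phenylene bis(N-isopropylcarbamate)
Conditions: i-PrNCO (2.4 equiv), Et3N (0.2 equiv), CH2Cl2, rt
Reagents that add atoms: isopropyl isocyanate CC(C)N=C=O
Why: Amine-catalysed addition of both phenols to the isocyanate (carbamoylation) should give the symmetrical bis(carbamate). The N–H carbamate is chosen because it is a strong directing group after N-silylation and is later removed by mild base.

Step 2
Reactants: 2 5-methoxy-1,3-phenylene bis(N-isopropylcarbamate)
Product: 6 5-methoxy-2-(trimethylsilyl)-1,3-phenylene bis(N-isopropylcarbamate), via bis(N-silyl) carbamate 3 (not isolated), via C2 aryllithium 4 (not isolated), via C-silylated bis(N-silyl) carbamate 5 (not isolated)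
Conditions: TMSOTf (2.2 equiv), TMEDA, Et2O, 0 °C to rt; then n-BuLi (3.5 equiv), TMEDA, −78 °C; TMSCl, −78 °C to rt; aq NH4Cl
Reagents that add atoms: chlorotrimethylsilane C[Si](C)(C)Cl
Why: Directed ortho-metalation: in situ N-silylation masks both N–H bonds, and n-BuLi/TMEDA should then remove the proton at C2, the only site flanked by two carbamate directing groups and more acidic than the sites beside the weaker methoxy director. C-Silylation with TMSCl and hydrolysis of the labile N–Si bonds on work-up should give 6.

Step 3
Reactants: 6 5-methoxy-2-(trimethylsilyl)-1,3-phenylene bis(N-isopropylcarbamate)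
Product: 8 5-methoxy-2-(trimethylsilyl)-1,3-phenylene bis(trifluoromethanesulfonate), via silylresorcinol 7 (not isolated)
Conditions: Et2NH, DBU, MeCN, 40 °C; then PhNTf2, rt (same flask)
Reagents that add atoms: N-phenylbis(trifluoromethanesulfonimide) O=S(=O)(N(c1ccccc1)S(=O)(=O)C(F)(F)F)C(F)(F)F
Why: DBU deprotonates each N–H and the aryloxide leaves by E1cB loss of isopropyl isocyanate, which diethylamine traps as a urea. The bis(phenoxide) 7 is O-sulfonylated by PhNTf2 without isolation, so the protodesilylation-prone silylresorcinol never meets acid.

Step 4
Reactants: 9 4'-hydroxy-2'-methoxyacetophenone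
Product: 10 1-[2-methoxy-4-(methoxymethoxy)phenyl]ethanone
Conditions: MOMCl, i-Pr2NEt, CH2Cl2, 0 °C to rt
Reagents that add atoms: chloromethyl methyl ether COCCl
Why: O-Alkylation of the phenol (acetal protection) should be clean. The acetal is stable to the base, fluoride, hydride, heat and oxidants used later and is removed by dilute acid.

Step 5
Reactants: 10 1-[2-methoxy-4-(methoxymethoxy)phenyl]ethanone; 11 dimethyl carbonate
Product: 12 methyl 3-[2-methoxy-4-(methoxymethoxy)phenyl]-3-oxopropanoate
Conditions: NaH (2.5 equiv), THF, reflux; AcOH quench
Reagents that add atoms: none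
Why: Crossed Claisen condensation of the methyl ketone enolate with the non-enolisable carbonate, driven by deprotonation of the β-keto ester product. A weak-acid quench keeps the acetal intact.

Step 6
Reactants: 12 methyl 3-[2-methoxy-4-(methoxymethoxy)phenyl]-3-oxopropanoate
Product: 13 phenyliodonium ylide of 12, methyl 3-[2-methoxy-4-(methoxymethoxy)phenyl]-3-oxo-2-(phenyl-λ3-iodanylidene)propanoate
Conditions: PhI(OAc)2, KOH, MeOH, 0 °C
Reagents that add atoms: (diacetoxyiodo)benzene CC(=O)OI(OC(C)=O)c1ccccc1
Why: Ligand exchange of the β-keto ester enolate at trivalent iodine followed by a second deprotonation is the standard preparation of β-dicarbonyl iodonium ylides. The ylide should precipitate and is used without long storage.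

Step 7
Reactants: 8 5-methoxy-2-(trimethylsilyl)-1,3-phenylene bis(trifluoromethanesulfonate); 13 phenyliodonium ylide of 12 (1.5 equiv)
Product: 16 methyl 6-methoxy-2-[2-methoxy-4-(methoxymethoxy)phenyl]-4-(trifluoromethylsulfonyloxy)benzofuran-3-carboxylate, via triflyloxy aryne 14 (not isolated), via aryl anion iodonium adduct 15 (not isolated)
Conditions: CsF (2.5 equiv), MeCN, rt
Reagents that add atoms: none
Why: CsF removes the silyl group of 8 with loss of one triflate and gives aryne 14, in which the remaining triflyloxy group on the carbon beside the triple bond withdraws inductively and distorts the aryne so that nucleophiles enter at the remote carbon, the future C7a. Ylide 13 reacts as an iodonium enolate: its ketone-derived oxygen adds at that carbon and leaves the negative charge on the carbon beside the triflate, the future C3a (zwitterion 15). The aryl anion then takes the ylide carbon, either by attack on trivalent iodine to a six-membered iodacycle followed by ligand coupling, or by direct 5-endo addition–elimination at the alkenyliodonium carbon; iodobenzene is lost either way, and the furan ring is closed as a five-membered anionic ring closure by the C3–C3a bond after O1–C7a has formed. The closest known reaction type is the annulation of arynes from 2-silylaryl triflates with iodonium ylides of β-diketones and β-keto esters to 3-acylbenzofurans; the 3-(triflyloxy)aryne adds only the regiochemical question. No stereocentre is formed. Three selectivities are needed: oxygen before carbon (the iodine-bearing carbon is shielded and the charge lies on oxygen), ketone oxygen rather than ester oxygen (it carries more enolate charge and leads to the aromatic 2-aryl-3-carboxylate), and attack remote from the triflate (set by the aryne distortion, against which the weak opposing effect of the methoxy group should not matter). Excess 13 and slow aryne generation at room temperature are meant to make ring closure faster than loss of triflate from 15.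

Step 8
Reactants: 16 methyl 6-methoxy-2-[2-methoxy-4-(methoxymethoxy)phenyl]-4-(trifluoromethylsulfonyloxy)benzofuran-3-carboxylate
Product: 17 methyl 4-hydroxy-6-methoxy-2-[2-methoxy-4-(methoxymethoxy)phenyl]benzofuran-3-carboxylate
Conditions: Bu4NF, THF, 0 °C to rt; aq NH4Cl
Reagents that add atoms: none
Why: Fluoride attacks the sulfonyl sulfur of the electron-poor aryl triflate and releases the C4 phenoxide (S–O cleavage). The methyl ester and the acetal are inert to fluoride under these conditions.

Step 9
Reactants: 17 methyl 4-hydroxy-6-methoxy-2-[2-methoxy-4-(methoxymethoxy)phenyl]benzofuran-3-carboxylate; 18 2-methylbut-3-yn-2-ol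
Product: 20 methyl 6-methoxy-2-[2-methoxy-4-(methoxymethoxy)phenyl]-4-[(2-methylbut-3-yn-2-yl)oxy]benzofuran-3-carboxylate, via propargylic trifluoroacetate 19 (not isolated)
Conditions: 18, (CF3CO)2O, DBU, MeCN, 0 °C; then 17, DBU, CuCl2·2H2O (cat.), MeCN, 0 °C to rt
Reagents that add atoms: none
Why: Copper-catalysed propargylic substitution: the copper acetylide of 19 ionises to an allenylidene-type electrophile that the phenoxide attacks at the tertiary carbon. This is the standard route to aryl 1,1-dimethylpropargyl ethers and works on hydrogen-bonded phenols.

Step 10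
Reactants: 20 methyl 6-methoxy-2-[2-methoxy-4-(methoxymethoxy)phenyl]-4-[(2-methylbut-3-yn-2-yl)oxy]benzofuran-3-carboxylate
Product: 21 methyl 6-methoxy-2-[2-methoxy-4-(methoxymethoxy)phenyl]-4-[(2-methylbut-3-en-2-yl)oxy]benzofuran-3-carboxylate
Conditions: H2 (1 atm), Pd/CaCO3–Pb(OAc)2 (Lindlar catalyst), quinoline, EtOAc, rt
Reagents that add atoms: none
Why: Lindlar semi-hydrogenation of the terminal alkyne should stop at the vinyl group. The tetrasubstituted furan double bond and the aryl ethers are not reduced on the poisoned catalyst.

Step 11
Reactants: 21 methyl 6-methoxy-2-[2-methoxy-4-(methoxymethoxy)phenyl]-4-[(2-methylbut-3-en-2-yl)oxy]benzofuran-3-carboxylate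
Product: 22 methyl 4-hydroxy-6-methoxy-2-[2-methoxy-4-(methoxymethoxy)phenyl]-5-(3-methylbut-2-en-1-yl)benzofuran-3-carboxylate
Conditions: PhNEt2, 140 °C
Reagents that add atoms: none
Why: Aromatic Claisen rearrangement: the [3,3] shift can rearomatise only at C5 because the other ortho carbon, C3a, is a ring-fusion carbon. Allyl inversion turns the 1,1-dimethylallyl ether into the C5 prenyl group, and the basic solvent suppresses acid-induced cyclisation of the product.

Step 12
Reactants: 22 methyl 4-hydroxy-6-methoxy-2-[2-methoxy-4-(methoxymethoxy)phenyl]-5-(3-methylbut-2-en-1-yl)benzofuran-3-carboxylate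
Product: 23 3-(hydroxymethyl)-6-methoxy-2-[2-methoxy-4-(methoxymethoxy)phenyl]-5-(3-methylbut-2-en-1-yl)benzofuran-4-ol
Conditions: i-Bu2AlH (4 equiv), CH2Cl2, −78 to 0 °C; aq KNaC4H4O6 (Rochelle salt)
Reagents that add atoms: none
Why: Hydride reduction of the ester to the primary alcohol; one equivalent is consumed by the phenol, hence the excess. The acetal and the alkene are inert, and 23 is oxidised promptly because it is a heterobenzylic alcohol on an electron-rich ring.

Step 13
Reactants: 23 3-(hydroxymethyl)-6-methoxy-2-[2-methoxy-4-(methoxymethoxy)phenyl]-5-(3-methylbut-2-en-1-yl)benzofuran-4-ol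
Product: 24 4-hydroxy-6-methoxy-2-[2-methoxy-4-(methoxymethoxy)phenyl]-5-(3-methylbut-2-en-1-yl)benzofuran-3-carbaldehyde
Conditions: MnO2 (activated, excess), CH2Cl2, rt
Reagents that add atoms: none
Why: MnO2 oxidises the activated heterobenzylic alcohol selectively and does not over-oxidise the aldehyde. The product aldehyde is stabilised by a hydrogen bond to the C4 hydroxyl.

Step 14
Reactants: 24 4-hydroxy-6-methoxy-2-[2-methoxy-4-(methoxymethoxy)phenyl]-5-(3-methylbut-2-en-1-yl)benzofuran-3-carbaldehyde
Product: 25 4-hydroxy-2-(4-hydroxy-2-methoxyphenyl)-6-methoxy-5-(3-methylbut-2-en-1-yl)benzofuran-3-carbaldehyde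
Conditions: HCl (dilute), MeOH, rt; aqueous work-up
Reagents that add atoms: none
Why: Acid-catalysed acetal exchange frees the ring B phenol. At room temperature the C4 hydroxyl, hydrogen-bonded to the aldehyde, should add to the prenyl alkene only slowly, and any dimethyl acetal of the aldehyde reverts on aqueous work-up.

## Compound list

1 | 5-methoxyresorcinol (5-methoxybenzene-1,3-diol) | COc1cc(O)cc(O)c1 | starting material
2 | 5-methoxy-1,3-phenylene bis(N-isopropylcarbamate) | COc1cc(OC(=O)NC(C)C)cc(OC(=O)NC(C)C)c1 | intermediate
3 | 5-methoxy-1,3-phenylene bis[N-isopropyl-N-(trimethylsilyl)carbamate] | COc1cc(OC(=O)N(C(C)C)[Si](C)(C)C)cc(OC(=O)N(C(C)C)[Si](C)(C)C)c1 | intermediate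
4 | 2-lithio derivative of 3, {4-methoxy-2,6-bis[(N-isopropyl-N-trimethylsilylcarbamoyl)oxy]phenyl}lithium | COc1cc(OC(=O)N(C(C)C)[Si](C)(C)C)c([Li])c(OC(=O)N(C(C)C)[Si](C)(C)C)c1 | intermediate
5 | 5-methoxy-2-(trimethylsilyl)-1,3-phenylene bis[N-isopropyl-N-(trimethylsilyl)carbamate] | COc1cc(OC(=O)N(C(C)C)[Si](C)(C)C)c([Si](C)(C)C)c(OC(=O)N(C(C)C)[Si](C)(C)C)c1 | intermediate
6 | 5-methoxy-2-(trimethylsilyl)-1,3-phenylene bis(N-isopropylcarbamate) | COc1cc(OC(=O)NC(C)C)c([Si](C)(C)C)c(OC(=O)NC(C)C)c1 | intermediate
7 | 5-methoxy-2-(trimethylsilyl)benzene-1,3-diol | COc1cc(O)c([Si](C)(C)C)c(O)c1 | intermediate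
8 | 5-methoxy-2-(trimethylsilyl)-1,3-phenylene bis(trifluoromethanesulfonate) | COc1cc(OS(=O)(=O)C(F)(F)F)c([Si](C)(C)C)c(OS(=O)(=O)C(F)(F)F)c1 | intermediate
9 | 4'-hydroxy-2'-methoxyacetophenone | CC(=O)c1ccc(O)cc1OC | starting material
10 | 1-[2-methoxy-4-(methoxymethoxy)phenyl]ethanone | CC(=O)c1ccc(OCOC)cc1OC | intermediate
11 | dimethyl carbonate | COC(=O)OC | starting material
12 | methyl 3-[2-methoxy-4-(methoxymethoxy)phenyl]-3-oxopropanoate | COC(=O)CC(=O)c1ccc(OCOC)cc1OC | intermediate
13 | phenyliodonium ylide of 12, methyl 3-[2-methoxy-4-(methoxymethoxy)phenyl]-3-oxo-2-(phenyl-λ3-iodanylidene)propanoate | COC(=O)[C-]([I+]c1ccccc1)C(=O)c1ccc(OCOC)cc1OC | intermediate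
14 | 5-methoxy-3-(trifluoromethylsulfonyloxy)benzyne (triple bond C1–C2, triflate on C3, methoxy on C5) | COC1=CC#CC(OS(=O)(=O)C(F)(F)F)=C1 | intermediate
15 | zwitterion, methyl 3-[2-methoxy-4-(methoxymethoxy)phenyl]-3-{[5-methoxy-3-(trifluoromethylsulfonyloxy)benzen-2-id-1-yl]oxy}-2-(phenyliodonio)prop-2-enoate (carbanion on the ring carbon between the O-alkenyl and triflyloxy carbons) | COC(=O)C([I+]c1ccccc1)=C(Oc1cc(OC)cc(OS(=O)(=O)C(F)(F)F)[c-]1)c1ccc(OCOC)cc1OC | intermediate
16 | methyl 6-methoxy-2-[2-methoxy-4-(methoxymethoxy)phenyl]-4-(trifluoromethylsulfonyloxy)benzofuran-3-carboxylate | COC(=O)c1c(-c2ccc(OCOC)cc2OC)oc2cc(OC)cc(OS(=O)(=O)C(F)(F)F)c12 | intermediate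
17 | methyl 4-hydroxy-6-methoxy-2-[2-methoxy-4-(methoxymethoxy)phenyl]benzofuran-3-carboxylate | COC(=O)c1c(-c2ccc(OCOC)cc2OC)oc2cc(OC)cc(O)c12 | intermediate
18 | 2-methylbut-3-yn-2-ol | CC(C)(O)C#C | starting material
19 | 2-methylbut-3-yn-2-yl trifluoroacetate | CC(C)(OC(=O)C(F)(F)F)C#C | intermediate
20 | methyl 6-methoxy-2-[2-methoxy-4-(methoxymethoxy)phenyl]-4-[(2-methylbut-3-yn-2-yl)oxy]benzofuran-3-carboxylate | COC(=O)c1c(-c2ccc(OCOC)cc2OC)oc2cc(OC)cc(OC(C)(C)C#C)c12 | intermediate
21 | methyl 6-methoxy-2-[2-methoxy-4-(methoxymethoxy)phenyl]-4-[(2-methylbut-3-en-2-yl)oxy]benzofuran-3-carboxylate | COC(=O)c1c(-c2ccc(OCOC)cc2OC)oc2cc(OC)cc(OC(C)(C)C=C)c12 | intermediate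
22 | methyl 4-hydroxy-6-methoxy-2-[2-methoxy-4-(methoxymethoxy)phenyl]-5-(3-methylbut-2-en-1-yl)benzofuran-3-carboxylate | COC(=O)c1c(-c2ccc(OCOC)cc2OC)oc2cc(OC)c(CC=C(C)C)c(O)c12 | intermediate
23 | 3-(hydroxymethyl)-6-methoxy-2-[2-methoxy-4-(methoxymethoxy)phenyl]-5-(3-methylbut-2-en-1-yl)benzofuran-4-ol | OCc1c(-c2ccc(OCOC)cc2OC)oc2cc(OC)c(CC=C(C)C)c(O)c12 | intermediate
24 | 4-hydroxy-6-methoxy-2-[2-methoxy-4-(methoxymethoxy)phenyl]-5-(3-methylbut-2-en-1-yl)benzofuran-3-carbaldehyde | O=Cc1c(-c2ccc(OCOC)cc2OC)oc2cc(OC)c(CC=C(C)C)c(O)c12 | intermediate
25 | 4-hydroxy-2-(4-hydroxy-2-methoxyphenyl)-6-methoxy-5-(3-methylbut-2-en-1-yl)benzofuran-3-carbaldehyde | COc1cc(O)ccc1-c1oc2cc(OC)c(CC=C(C)C)c(O)c2c1C=O | target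

## Step count and least certain steps

Total: 14 steps. Longest linear sequence: 11 steps (steps 1–3 or steps 4–6, then steps 7–14).

**Step 7 (key step).**
- What may go wrong: the carbanion beside the triflate may expel triflate and generate a second aryne before it closes the ring. The ylide may add through carbon first and reverse the orientation. The ylide may also decompose under fluoride faster than the aryne forms.
- Fallback (sets out from 2 and 10, returns at 17): the furan would be closed by alkoxycarbonylative cyclisation of an ortho-alkynylphenol instead of an aryne annulation.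
  - 2 is taken through 3 and 4 as in step 2, and the aryllithium is quenched with iodine to give 2-iodo-5-methoxy-1,3-phenylene bis(N-isopropylcarbamate) F1.
  - 10 is converted through its enol diethyl phosphate (LiN(i-Pr)2, ClP(O)(OEt)2, then LiN(i-Pr)2) into 1-ethynyl-2-methoxy-4-(methoxymethoxy)benzene F2.
  - Sonogashira coupling of F1 with F2 (PdCl2(PPh3)2, CuI, Et3N, DMF) should give 5-methoxy-2-{[2-methoxy-4-(methoxymethoxy)phenyl]ethynyl}-1,3-phenylene bis(N-isopropylcarbamate) F3.
  - The carbamates are removed as in step 3 (Et2NH, DBU, MeCN) to give 5-methoxy-2-{[2-methoxy-4-(methoxymethoxy)phenyl]ethynyl}benzene-1,3-diol F4.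
  - F4 is cyclised under CO in MeOH with catalytic PdCl2, CuCl2 as oxidant and NaOAc. Because F4 is symmetrical, either hydroxyl closes to the same furan and the other becomes the C4 hydroxyl, so 17 should result directly and step 8 is not needed.

**Step 9.**
- What may go wrong: O-alkylation of the hindered, hydrogen-bonded C4 phenol by the tertiary electrophile may be slow, and elimination of 19 to the enyne may then take over.
- Fallback (sets out from 17, returns at 21): Tsuji–Trost O-allylation of 17 with tert-butyl 2-methylbut-3-en-2-yl carbonate (C=CC(C)(C)OC(=O)OC(C)(C)C) and Pd(PPh3)4 in THF at 0 °C. Under kinetic control the phenoxide should attack the more substituted end of the 1,1-dimethylallyl palladium complex. This gives 21 directly and makes 20 and step 10 unnecessary.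

**Step 14.**
- What may go wrong: acid-catalysed addition of the C4 hydroxyl to the prenyl alkene (chroman formation) may compete with acetal cleavage.
- Fallback (sets out from 20, returns at 25): the acetal would be removed before the prenyl group and the free C4 hydroxyl coexist.
  - 20, whose tertiary propargylic ether ionises far less readily than the allylic ether 21, is treated with dilute HCl in MeOH to give methyl 2-(4-hydroxy-2-methoxyphenyl)-6-methoxy-4-[(2-methylbut-3-yn-2-yl)oxy]benzofuran-3-carboxylate F5.
  - Semi-hydrogenation as in step 10 gives methyl 2-(4-hydroxy-2-methoxyphenyl)-6-methoxy-4-[(2-methylbut-3-en-2-yl)oxy]benzofuran-3-carboxylate F6.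
  - Claisen rearrangement as in step 11 gives methyl 4-hydroxy-2-(4-hydroxy-2-methoxyphenyl)-6-methoxy-5-(3-methylbut-2-en-1-yl)benzofuran-3-carboxylate F7.
  - Reduction with excess i-Bu2AlH gives 3-(hydroxymethyl)-2-(4-hydroxy-2-methoxyphenyl)-6-methoxy-5-(3-methylbut-2-en-1-yl)benzofuran-4-ol F8.
  - MnO2 oxidation as in step 13 should give 25 with no acid after the prenyl group is in place.

## Further compounds

F1 | step 7 | 2-iodo-5-methoxy-1,3-phenylene bis(N-isopropylcarbamate) | COc1cc(OC(=O)NC(C)C)c(I)c(OC(=O)NC(C)C)c1
F2 | step 7 | 1-ethynyl-2-methoxy-4-(methoxymethoxy)benzene | C#Cc1ccc(OCOC)cc1OC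
F3 | step 7 | 5-methoxy-2-{[2-methoxy-4-(methoxymethoxy)phenyl]ethynyl}-1,3-phenylene bis(N-isopropylcarbamate) | COc1cc(OC(=O)NC(C)C)c(C#Cc2ccc(OCOC)cc2OC)c(OC(=O)NC(C)C)c1
F4 | step 7 | 5-methoxy-2-{[2-methoxy-4-(methoxymethoxy)phenyl]ethynyl}benzene-1,3-diol | COc1cc(O)c(C#Cc2ccc(OCOC)cc2OC)c(O)c1
F0 | step 9 | none | none
F5 | step 14 | methyl 2-(4-hydroxy-2-methoxyphenyl)-6-methoxy-4-[(2-methylbut-3-yn-2-yl)oxy]benzofuran-3-carboxylate | COC(=O)c1c(-c2ccc(O)cc2OC)oc2cc(OC)cc(OC(C)(C)C#C)c12
F6 | step 14 | methyl 2-(4-hydroxy-2-methoxyphenyl)-6-methoxy-4-[(2-methylbut-3-en-2-yl)oxy]benzofuran-3-carboxylate | COC(=O)c1c(-c2ccc(O)cc2OC)oc2cc(OC)cc(OC(C)(C)C=C)c12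
F7 | step 14 | methyl 4-hydroxy-2-(4-hydroxy-2-methoxyphenyl)-6-methoxy-5-(3-methylbut-2-en-1-yl)benzofuran-3-carboxylate | COC(=O)c1c(-c2ccc(O)cc2OC)oc2cc(OC)c(CC=C(C)C)c(O)c12
F8 | step 14 | 3-(hydroxymethyl)-2-(4-hydroxy-2-methoxyphenyl)-6-methoxy-5-(3-methylbut-2-en-1-yl)benzofuran-4-ol | OCc1c(-c2ccc(O)cc2OC)oc2cc(OC)c(CC=C(C)C)c(O)c12
A1 | alternative 1 | 4,6-dimethoxy-2-[2-methoxy-4-(triisopropylsilyloxy)phenyl]benzofuran-3-carbaldehyde | COc1cc(OC)c2c(C=O)c(-c3ccc(O[Si](C(C)C)(C(C)C)C(C)C)cc3OC)oc2c1
A2 | alternative 1 | 4,6-dimethoxybenzofuran | COc1cc(OC)c2ccoc2c1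
A3 | alternative 1 | 2-[2-methoxy-4-(triisopropylsilyloxy)phenyl]-4,4,5,5-tetramethyl-1,3,2-dioxaborolane | COc1cc(O[Si](C(C)C)(C(C)C)C(C)C)ccc1B1OC(C)(C)C(C)(C)O1
A4 | alternative 2 | methyl 4-hydroxy-6-methoxy-5-(3-methylbut-2-enyl)-2-[2-methoxy-4-(triisopropylsilyloxy)phenyl]benzofuran-3-carboxylate | COC(=O)c1c(-c2ccc(O[Si](C(C)C)(C(C)C)C(C)C)cc2OC)oc2cc(OC)c(CC=C(C)C)c(O)c12
A5 | alternative 2 | methyl 5-(2-diazoacetyl)-2-[2-methoxy-4-(triisopropylsilyloxy)phenyl]furan-3-carboxylate | COC(=O)c1cc(C(=O)C=[N+]=[N-])oc1-c1ccc(O[Si](C(C)C)(C(C)C)C(C)C)cc1OC
A6 | alternative 2 | 1-methoxy-5-methylhex-4-en-1-yne | COC#CCC=C(C)C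
A7 | alternative 3 | 4-(benzyloxy)-6-methoxy-2-[2-methoxy-4-(triisopropylsilyloxy)phenyl]-3-methylbenzofuran | Cc1c(-c2ccc(O[Si](C(C)C)(C(C)C)C(C)C)cc2OC)oc2cc(OC)cc(OCc3ccccc3)c12
A8 | alternative 3 | 2-acetyl-3-(benzyloxy)-5-methoxyphenyl 2-methoxy-4-(triisopropylsilyloxy)benzoate | CC(=O)c1c(OCc2ccccc2)cc(OC)cc1OC(=O)c1ccc(O[Si](C(C)C)(C(C)C)C(C)C)cc1OC
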